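# Proposed synthesis of methyl 2-[2-(hydroxymethyl)-4,6-dimethoxyphenoxy]-4-methyl-6-[(3-methylbut-2-en-1-yl)oxy]benzoate (14)

## The problem

The target 14 is an achiral diaryl ether that is crowded on both sides of the ether oxygen. Ring A is a methyl benzoate whose ester carbon C1 lies between a prenyl ether at C2 and the aryloxy group at C6, with a methyl group at C4. Ring B carries the ether oxygen at C1' between a hydroxymethyl group at C2' and a methoxy group at C6', with a second methoxy group at C4'. The central task is therefore a di-ortho-substituted diaryl ether bond, which a direct coupling of two finished, electron-rich arenes would have to force. There is no stereocentre in 14, so any sp3 centre made on the way needs no control, only clean removal. Three groups are fragile: the prenyl aryl ether (acid, electrophilic halogen or iodine, hydrogenation catalysts, long exposure to quinones, strong heating), the primary benzylic alcohol (oxidation), and the 2,6-dioxygenated benzoic acid unit (decarboxylation in hot acid). As an ester, that last unit is also a Dieckmann acceptor for any enolate tethered to the ortho oxygen. The enabling feature is that the oxygens on C4' and C6' of ring B are 1,3-related, with the ether carbon C1' and the hydroxymethyl carbon C2' beside them. Two hydrogens richer, ring B is a 4-aryloxy-5-(hydroxymethyl)cyclohexane-1,3-dione. In that form C1'–C2' is a Michael bond from the oxygen-bearing α-carbon of an aryloxyacetone to the β-carbon of 2(5H)-furanone, and C4'–C5' is a Claisen bond from the ketone methyl group to the lactone carbonyl. Opening of the lactone releases the hydroxymethyl group unprotected, and the diaryl ether starts as an ordinary phenol O-alkylation on ring A.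

## Retrosynthesis

**14 from 13: three O–CH3 bonds.** The ester O–methyl bond and the two aryl O–methyl bonds of 14 are cut together, leading to 13, which holds a carboxylic acid and a resorcinol. This is preferred to carrying the methyl groups through, because the key step needs ring A as a carboxylate and delivers the ring B oxygens as carbonyl groups. One alkylation sets all three methyl groups, and carboxylate alkylation is the one esterification that the two ortho substituents do not retard. The forward step must leave the benzylic alcohol untouched, which a carbonate base ensures.

**13 from 10: removal of two hydrogens.** No skeletal bond is cut; 13 is the aromatic tautomer of the enedione that results when 10 loses the hydrogens on its two adjacent sp3 ring carbons. The usual ways of turning a cyclohexane-1,3-dione into a resorcinol clash with this substrate. Halogen or iodine reagents and hot Pd/C endanger the prenyl group, and aerobic catalysis by divalent palladium oxidises the benzylic alcohol once the ring is aromatic. The plan therefore converts 10 by soft enolisation into the bis(silyloxy)cyclohexadiene 11, in which the acid and the alcohol are capped as well. A quinone then abstracts hydride at 0 °C to give the arene 12, and methanolysis gives 13. What is asked of the forward reaction is complete double enol silylation and a short, cold contact with the oxidant.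

**10 from 7 and 8: the key cut, C1'–C2' and C4'–C5'.** The neighbouring cut through the diaryl ether oxygen would require an Ullmann or SNAr coupling between two arenes that are each di-ortho-substituted and electron-rich. Cutting ring B instead leaves the ether as the alkyl aryl ether of 7, and the four-carbon partner 8 is commercial. The forward reaction passes through the Michael adduct 9 and must meet three demands:
- conjugate addition from the aryloxy-bearing carbon of the ketone;
- ring closure from its methyl group;
- no reaction at the ring A carboxyl group, which is why 7 is an acid and reacts as its carboxylate.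

**7 from 6 from 5: ketone and acid unmasked in a fixed order.** A methyl ester ortho to an –OCH2C(O)CH3 chain is a classical Dieckmann substrate. Under hydroxide the ketone enolate would close onto the ester through a five-membered transition state faster than the shielded ester is hydrolysed. Alkylating the phenol with an α-halo ketone and then saponifying is therefore not safe. The ketone is carried as its secondary alcohol: 7 comes from 6 by oxidation, and 6 from ester 5 by hydrolysis while no enolisable ketone is present. This costs one step. The stereocentre in 5 and 6 is racemic and is erased in 7.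

**5 from 3 and 4, and 3 from 1 and 2: two O–alkyl bonds on a symmetric diphenol.** Opening of racemic propylene oxide 4 by the phenoxide of 3 gives the 2-hydroxypropyl ether 5 in one step. Phenol 3 comes from the commercial symmetric benzoate 1 and prenyl bromide 2. Mono-alkylation is expected to stop by itself, because the remaining hydroxyl of 3 is locked in a hydrogen bond to the ester carbonyl. All carbons of ring A and its substituents are thus bought in 1.

## Roads not taken

**Alternative 1:** Ring A is cut at C1–C2 and C5–C6 and assembled by a pyrone Diels–Alder reaction. In the forward direction 6-(benzyloxy)-4-methyl-2H-pyran-2-one A1 and the ynoate of the ring B phenol, methyl 3-[2-({[tert-butyl(dimethyl)silyl]oxy}methyl)-4,6-dimethoxyphenoxy]prop-2-ynoate A2, would be heated. The [4+2] adduct would lose its lactone bridge by decarboxylation and give the benzoate A3.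
- Merits: The polarisation of the partners agrees, since the unsubstituted diene terminus of A1 is its nucleophilic end and meets the aryloxy-bearing β-carbon of A2. The ester enters as the methyl ester, so no shielded ester is hydrolysed. Ring B is an arene throughout, so no oxidation-level correction is needed. In these respects this road is cleaner than the chosen one.
- Weak points: A2 is an aryl ynol ether that must be built on a ring B phenol which is itself not commercial. Its donor oxygen lowers the dienophilicity of the triple bond, so prolonged heating is to be expected. The prenyl group cannot be carried: A3 holds a benzyl placeholder that must be removed by hydrogenolysis and replaced, and the silyl ether must then be cleaved, three steps after the key step.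
- Comparison: Two branches of several steps each and three end-game steps stand against seven linear steps from 1 in the chosen plan, which needs no protecting group on ring B.

**Alternative 2:** Ring B is cut at C6'–C5', C4'–C3' and C6'–C1' (Danheiser benzannulation). The cyclobutenone methyl 2-{[2-({[tert-butyl(dimethyl)silyl]oxy}methyl)-4-oxocyclobut-2-en-1-yl]oxy}-4-methyl-6-[(3-methylbut-2-en-1-yl)oxy]benzoate A4 would be heated with methoxyethyne A5. Electrocyclic opening, [2+2] addition of the alkyne, a second opening and a 6π closure would give the phenol A6.
- Merits: The substitution pattern of ring B is dictated by the mechanism, the ring is formed at the aromatic oxidation level, and, as in the chosen plan, the ether starts as an sp3 C–O bond. Not needing a dehydrogenation is a real advantage over the chosen plan.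
- Weak points: A4 carries the whole of ring A on a strained, base-sensitive four-membered ketone, and no short, reliable preparation of it is evident. A5 is volatile and unstable. The thermal cascade exposes the prenyl aryl ether to prolonged heating. A6 still needs one methylation and a desilylation.
- Comparison: The chosen plan sets against this a key-step precursor, 7, that is four ordinary steps from 1, and a commercial partner, 8.

**Alternative 3:** Ring A is cut at the ether bond O–C6 and at the C1–carboxyl bond. CsF would release an aryne from 5-methyl-3-[(3-methylbut-2-en-1-yl)oxy]-2-(trimethylsilyl)phenyl trifluoromethanesulfonate A7. The phenoxide of 2-({[tert-butyl(dimethyl)silyl]oxy}methyl)-4,6-dimethoxyphenol A8 would add at C6, remote from the prenyloxy group, and the aryl anion at C1 would be trapped by carbon dioxide A9 to give the acid A10.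
- Merits: This is the most convergent road. Its regiochemistry rests on the well-established inductive control by an alkoxy group next to the aryne. The crowded ether and the carboxyl group are made in one operation without any oxidation-level change, and only esterification and desilylation follow. In convergence and in avoiding a dehydrogenation it is better than the chosen plan.
- Weak points: The aryl anion must be carboxylated faster than it is protonated by any proton source in the flask. Three-component carboxylations of arynes are best established for neutral nitrogen nucleophiles, and a phenoxide itself binds A9 reversibly. A7 needs a silyl group placed between two oxygen substituents, and A8 also needs several steps.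
- Comparison: The total step count is higher than seven. The chosen plan offers one linear sequence of classical ionic reactions from a single commercial benzoate, and a key step whose foreseeable failure modes each have a remedy.

Key step: step 5

Assumption: 4 is used as the racemate, and 5, 6, 9 and 10 are carried as racemates or diastereomer mixtures, because every stereocentre they contain is destroyed before the achiral target.

## Route

Step 1
Reactants: 1 methyl 2,6-dihydroxy-4-methylbenzoate; 2 prenyl bromide (1-bromo-3-methylbut-2-ene)
Product: 3 methyl 2-hydroxy-4-methyl-6-[(3-methylbut-2-en-1-yl)oxy]benzoate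
Conditions: 2 (1.05 equiv), K2CO3 (1.2 equiv), acetone, reflux
Reagents that add atoms: none
Why: Williamson ether synthesis; after the first alkylation the remaining hydroxyl is held in a hydrogen bond to the ester carbonyl and is much less acidic and nucleophilic, so one equivalent of 2 should stop at the mono-ether.

Step 2
Reactants: 3 methyl 2-hydroxy-4-methyl-6-[(3-methylbut-2-en-1-yl)oxy]benzoate; 4 racemic propylene oxide (2-methyloxirane)
Product: 5 racemic methyl 2-(2-hydroxypropoxy)-4-methyl-6-[(3-methylbut-2-en-1-yl)oxy]benzoate
Conditions: 4 (5 equiv), K2CO3 (0.3 equiv), DMF, 90 °C, sealed tube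
Reagents that add atoms: none
Why: Base-catalysed SN2 opening of the epoxide by the phenoxide at the unsubstituted carbon installs the three-carbon chain with the future ketone masked as a secondary alcohol; the new stereocentre is racemic and is removed in step 4, and any transesterification of the new alkoxide onto the ester is harmless because hydrolysis follows.

Step 3
Reactants: 5 racemic methyl 2-(2-hydroxypropoxy)-4-methyl-6-[(3-methylbut-2-en-1-yl)oxy]benzoate
Product: 6 racemic 2-(2-hydroxypropoxy)-4-methyl-6-[(3-methylbut-2-en-1-yl)oxy]benzoic acid
Conditions: KOH (10 equiv), EtOH/H2O 3:1, reflux; then 1 M HCl, 0 °C, to pH 3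
Reagents that add atoms: potassium hydroxide, [K+].[OH-]
Why: Saponification of the shielded ester with excess hydroxide at reflux, possibly assisted by the neighbouring alkoxide; no enolisable ketone is present, so no Dieckmann closure can compete, the prenyl ether is inert to base, and cold acidification avoids decarboxylation and prenyl loss.

Step 4
Reactants: 6 racemic 2-(2-hydroxypropoxy)-4-methyl-6-[(3-methylbut-2-en-1-yl)oxy]benzoic acid
Product: 7 4-methyl-6-[(3-methylbut-2-en-1-yl)oxy]-2-(2-oxopropoxy)benzoic acid
Conditions: Dess–Martin periodinane (1.3 equiv), pyridine (3 equiv), CH2Cl2, 0 °C to rt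
Reagents that add atoms: none
Why: Dess–Martin oxidation of a secondary alcohol to the methyl ketone under buffered, near-neutral conditions that tolerate the free acid, the trisubstituted alkene and both aryl ethers.

Step 5
Reactants: 7 4-methyl-6-[(3-methylbut-2-en-1-yl)oxy]-2-(2-oxopropoxy)benzoic acid; 8 2(5H)-furanone
Product: 10 2-{[6-(hydroxymethyl)-2,4-dioxocyclohexyl]oxy}-4-methyl-6-[(3-methylbut-2-en-1-yl)oxy]benzoic acid as a racemic mixture of diastereomers, via lactone Michael adduct 9 (not isolated)
Conditions: KOt-Bu (3.2 equiv), THF/DMPU 5:1, −10 °C; 8 (1.1 equiv) in THF added over 2 h; to rt; then 1 M HCl, 0 °C, to pH 3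
Reagents that add atoms: none
Why: With three equivalents of KOt-Bu, 7 becomes its potassium carboxylate and, under equilibrating conditions, mainly the enolate on the aryloxy-bearing methylene, the more acidic α-position because of the inductive pull of the ether oxygen. This enolate adds to the β-carbon of 8 (bond C1'–C2'), and proton transfer from the lactone enolate to the ketone side gives the methyl ketone enolate of 9. That enolate attacks the lactone carbonyl in a 6-exo-trig Claisen (Dieckmann-type) closure (bond C4'–C5'), the tetrahedral intermediate expels the ring oxygen as the primary alkoxide, and ring B appears as the cyclohexane-1,3-dione with the hydroxymethyl group free. Deprotonation of the dione to its stabilised enolate is the irreversible end point that pulls the reversible Michael and proton-transfer equilibria forward. The closest known reaction type is the consecutive Michael–Claisen annulation of substituted acetones with α,β-unsaturated esters to cyclohexane-1,3-diones, in which the more substituted α-carbon adds first and the methyl group closes the ring, as in a Robinson annulation. The two new stereocentres (the ring carbons bearing the aryloxy and the hydroxymethyl group) are under no control beyond epimerisation of the carbon next to the carbonyl toward the trans isomer, and both are erased in step 6, so a mixture is accepted. The selectivities needed are Michael addition from the aryloxy side with Claisen closure from the methyl side, secured by the acidity difference and by the fact that in 9 only the methyl enolate can reach the lactone carbonyl through a six-membered transition state, and chemoselectivity against closure onto ring A, secured by carrying its carboxyl group as the unreactive carboxylate. Slow addition of 8 at −10 °C keeps its γ-deprotonation and self-addition down.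

Step 6
Reactants: 10 2-{[6-(hydroxymethyl)-2,4-dioxocyclohexyl]oxy}-4-methyl-6-[(3-methylbut-2-en-1-yl)oxy]benzoic acid
Product: 13 2-[2,4-dihydroxy-6-(hydroxymethyl)phenoxy]-4-methyl-6-[(3-methylbut-2-en-1-yl)oxy]benzoic acid, via tetrakis(trimethylsilyl) dienol ether 11 (not isolated), via tetrakis(trimethylsilyl) arene 12 (not isolated)
Conditions: TMSOTf (5 equiv), Et3N (6 equiv), CH2Cl2, 0 °C; evaporation, pentane, filtration; DDQ (1.05 equiv), 2,4,6-collidine (1.5 equiv), benzene, 0 °C to rt; MeOH, citric acid (cat.), rt
Reagents that add atoms: none
Why: Soft enolisation turns the dione into a bis(silyloxy)cyclohexadiene and caps the acid and the alcohol; DDQ dehydrogenation of this silyl dienol ether (hydride abstraction from an allylic ring CH, then proton loss) aromatises ring B at 0 °C, far faster than DDQ attacks a prenyl aryl ether in dry solvent, and methanolysis strips the four silyl groups. Both ring stereocentres disappear here.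

Step 7
Reactants: 13 2-[2,4-dihydroxy-6-(hydroxymethyl)phenoxy]-4-methyl-6-[(3-methylbut-2-en-1-yl)oxy]benzoic acid
Product: 14 methyl 2-[2-(hydroxymethyl)-4,6-dimethoxyphenoxy]-4-methyl-6-[(3-methylbut-2-en-1-yl)oxy]benzoate
Conditions: MeI (5 equiv), K2CO3 (5 equiv), DMF, rt
Reagents that add atoms: iodomethane, CI
Why: SN2 O-methylation of the carboxylate and of both phenoxides; K2CO3 does not deprotonate the benzylic alcohol, and alkylation at the carboxylate oxygen is not hindered by the two ortho substituents that would block a Fischer esterification.

## Compound list

1 | methyl 2,6-dihydroxy-4-methylbenzoate | COC(=O)c1c(O)cc(C)cc1O | starting material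
2 | prenyl bromide (1-bromo-3-methylbut-2-ene) | CC(C)=CCBr | starting material
3 | methyl 2-hydroxy-4-methyl-6-[(3-methylbut-2-en-1-yl)oxy]benzoate | COC(=O)c1c(O)cc(C)cc1OCC=C(C)C | intermediate
4 | racemic propylene oxide (2-methyloxirane) | CC1CO1 | starting material
5 | racemic methyl 2-(2-hydroxypropoxy)-4-methyl-6-[(3-methylbut-2-en-1-yl)oxy]benzoate | COC(=O)c1c(OCC(C)O)cc(C)cc1OCC=C(C)C | intermediate
6 | racemic 2-(2-hydroxypropoxy)-4-methyl-6-[(3-methylbut-2-en-1-yl)oxy]benzoic acid | CC(O)COc1cc(C)cc(OCC=C(C)C)c1C(=O)O | intermediate
7 | 4-methyl-6-[(3-methylbut-2-en-1-yl)oxy]-2-(2-oxopropoxy)benzoic acid | CC(=O)COc1cc(C)cc(OCC=C(C)C)c1C(=O)O | intermediate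
8 | 2(5H)-furanone | O=C1OCC=C1 | starting material
9 | 4-methyl-6-[(3-methylbut-2-en-1-yl)oxy]-2-[2-oxo-1-(5-oxooxolan-3-yl)propoxy]benzoic acid (Michael adduct, diastereomer mixture, not isolated) | CC(=O)C(Oc1cc(C)cc(OCC=C(C)C)c1C(=O)O)C1COC(=O)C1 | intermediate
10 | 2-{[6-(hydroxymethyl)-2,4-dioxocyclohexyl]oxy}-4-methyl-6-[(3-methylbut-2-en-1-yl)oxy]benzoic acid (racemic diastereomer mixture) | CC(C)=CCOc1cc(C)cc(OC2C(CO)CC(=O)CC2=O)c1C(=O)O | intermediate
11 | trimethylsilyl 4-methyl-6-[(3-methylbut-2-en-1-yl)oxy]-2-({2,4-bis[(trimethylsilyl)oxy]-6-{[(trimethylsilyl)oxy]methyl}cyclohexa-1,3-dien-1-yl}oxy)benzoate (racemic, drawn as one double-bond isomer, not isolated) | CC(C)=CCOc1cc(C)cc(OC2=C(O[Si](C)(C)C)C=C(O[Si](C)(C)C)CC2CO[Si](C)(C)C)c1C(=O)O[Si](C)(C)C | intermediate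
12 | trimethylsilyl 4-methyl-6-[(3-methylbut-2-en-1-yl)oxy]-2-(2,4-bis[(trimethylsilyl)oxy]-6-{[(trimethylsilyl)oxy]methyl}phenoxy)benzoate (not isolated) | CC(C)=CCOc1cc(C)cc(Oc2c(CO[Si](C)(C)C)cc(O[Si](C)(C)C)cc2O[Si](C)(C)C)c1C(=O)O[Si](C)(C)C | intermediate
13 | 2-[2,4-dihydroxy-6-(hydroxymethyl)phenoxy]-4-methyl-6-[(3-methylbut-2-en-1-yl)oxy]benzoic acid | CC(C)=CCOc1cc(C)cc(Oc2c(CO)cc(O)cc2O)c1C(=O)O | intermediate
14 | methyl 2-[2-(hydroxymethyl)-4,6-dimethoxyphenoxy]-4-methyl-6-[(3-methylbut-2-en-1-yl)oxy]benzoate | COC(=O)c1c(OCC=C(C)C)cc(C)cc1Oc1c(CO)cc(OC)cc1OC | target

## Step count and least certain steps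

Total step count: 7 (step 6 is one telescoped operation). Longest linear sequence: 7 steps from 1.

**Step 5 (key step).** The most likely failure is consumption of 8 by γ-deprotonation and self-addition, since its anion is an aromatic furanolate, so that the conjugate addition to 7 starves. Conjugate addition through the methyl-side enolate (leading to the regioisomeric ring) and a second addition at the remaining acidic methine of 9 are also conceivable. Fallback: set out from 7 and replace 8 by the acyclic acceptor methyl (E)-4-{[tert-butyl(dimethyl)silyl]oxy}but-2-enoate, the ester class for which this annulation is documented and which has no aromatic anion open to it. Under the same base the Claisen step expels methoxide and should give the silyl ether 2-{[6-({[tert-butyl(dimethyl)silyl]oxy}methyl)-2,4-dioxocyclohexyl]oxy}-4-methyl-6-[(3-methylbut-2-en-1-yl)oxy]benzoic acid F1. Bu4NF buffered with acetic acid in THF removes the silyl group and returns the route to 10.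

**Step 6.** Several processes could spoil it:
- incomplete second enol silylation, which leaves a mono-silylated enone that the quinone does not oxidise in the cold;
- protodesilylation by the acidic hydroquinone before hydride abstraction;
- oxidative cleavage of the prenyl ether on prolonged contact with DDQ;
- ionisation of the allylic aryloxy group in a minor diene isomer by the silyl triflate, which would aromatise the ring by loss of ring A and not by oxidation.

Fallback: set out from 10 and protect the primary alcohol (TBSCl, imidazole, DMF, then methanolic K2CO3 to cleave the silyl ester and silyl enol ether) to give 2-{[6-({[tert-butyl(dimethyl)silyl]oxy}methyl)-2,4-dioxocyclohexyl]oxy}-4-methyl-6-[(3-methylbut-2-en-1-yl)oxy]benzoic acid F1. With no oxidisable alcohol left, the catalytic aerobic dehydrogenation of cyclohexanones to phenols (Pd(TFA)2, 2-(dimethylamino)pyridine, TsOH, O2, DMSO, 80 °C) can be used. It should give 2-[2-({[tert-butyl(dimethyl)silyl]oxy}methyl)-4,6-dihydroxyphenoxy]-4-methyl-6-[(3-methylbut-2-en-1-yl)oxy]benzoic acid F2. Bu4NF in THF then returns the route to 13.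

**Step 2.** The chelated, ortho-substituted phenoxide may open the epoxide slowly, attack at the substituted epoxide carbon may compete, and 4 may oligomerise on the product alkoxide once the phenol is used up. Fallback: set out from 3 and alkylate with chloroacetone (K2CO3, KI, acetone, reflux) to give methyl 4-methyl-6-[(3-methylbut-2-en-1-yl)oxy]-2-(2-oxopropoxy)benzoate F3. Reduce it at once with NaBH4 in MeOH at 0 °C, which leaves the shielded ester alone and returns the route to 5. The keto ester is thus never exposed to hydroxide.

**Step 3.** Hydrolysis may stall because both ortho substituents shield the ester carbonyl, and warm acidification would invite decarboxylation or loss of the prenyl group. Fallback: set out from 5 and cleave the ester at its methyl carbon, not at the carbonyl, by SN2 dealkylation with lithium propane-1-thiolate (LiSPr) in DMF at rt. This ignores the shielding and, after cold acidification, arrives at 6 without any new intermediate.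

## Further compounds

F1 | step 5 | 2-{[6-({[tert-butyl(dimethyl)silyl]oxy}methyl)-2,4-dioxocyclohexyl]oxy}-4-methyl-6-[(3-methylbut-2-en-1-yl)oxy]benzoic acid | CC(C)=CCOc1cc(C)cc(OC2C(CO[Si](C)(C)C(C)(C)C)CC(=O)CC2=O)c1C(=O)O
F2 | step 6 | 2-[2-({[tert-butyl(dimethyl)silyl]oxy}methyl)-4,6-dihydroxyphenoxy]-4-methyl-6-[(3-methylbut-2-en-1-yl)oxy]benzoic acid | CC(C)=CCOc1cc(C)cc(Oc2c(CO[Si](C)(C)C(C)(C)C)cc(O)cc2O)c1C(=O)O
F3 | step 2 | methyl 4-methyl-6-[(3-methylbut-2-en-1-yl)oxy]-2-(2-oxopropoxy)benzoate | COC(=O)c1c(OCC(C)=O)cc(C)cc1OCC=C(C)C
F0 | step 3 | none | none
A1 | alternative 1 | 6-(benzyloxy)-4-methyl-2H-pyran-2-one | Cc1cc(=O)oc(OCc2ccccc2)c1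
A2 | alternative 1 | methyl 3-[2-({[tert-butyl(dimethyl)silyl]oxy}methyl)-4,6-dimethoxyphenoxy]prop-2-ynoate | COC(=O)C#COc1c(CO[Si](C)(C)C(C)(C)C)cc(OC)cc1OC
A3 | alternative 1 | methyl 2-(benzyloxy)-6-[2-({[tert-butyl(dimethyl)silyl]oxy}methyl)-4,6-dimethoxyphenoxy]-4-methylbenzoate | COC(=O)c1c(OCc2ccccc2)cc(C)cc1Oc1c(CO[Si](C)(C)C(C)(C)C)cc(OC)cc1OC
A4 | alternative 2 | methyl 2-{[2-({[tert-butyl(dimethyl)silyl]oxy}methyl)-4-oxocyclobut-2-en-1-yl]oxy}-4-methyl-6-[(3-methylbut-2-en-1-yl)oxy]benzoate | COC(=O)c1c(OCC=C(C)C)cc(C)cc1OC1C(=O)C=C1CO[Si](C)(C)C(C)(C)C
A5 | alternative 2 | methoxyethyne | COC#C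
A6 | alternative 2 | methyl 2-[2-({[tert-butyl(dimethyl)silyl]oxy}methyl)-6-hydroxy-4-methoxyphenoxy]-4-methyl-6-[(3-methylbut-2-en-1-yl)oxy]benzoate | COC(=O)c1c(OCC=C(C)C)cc(C)cc1Oc1c(CO[Si](C)(C)C(C)(C)C)cc(OC)cc1O
A7 | alternative 3 | 5-methyl-3-[(3-methylbut-2-en-1-yl)oxy]-2-(trimethylsilyl)phenyl trifluoromethanesulfonate | CC(C)=CCOc1cc(C)cc(OS(=O)(=O)C(F)(F)F)c1[Si](C)(C)C
A8 | alternative 3 | 2-({[tert-butyl(dimethyl)silyl]oxy}methyl)-4,6-dimethoxyphenol | COc1cc(CO[Si](C)(C)C(C)(C)C)c(O)c(OC)c1
A9 | alternative 3 | carbon dioxide | O=C=O
A10 | alternative 3 | 2-[2-({[tert-butyl(dimethyl)silyl]oxy}methyl)-4,6-dimethoxyphenoxy]-4-methyl-6-[(3-methylbut-2-en-1-yl)oxy]benzoic acid | CC(C)=CCOc1cc(C)cc(Oc2c(CO[Si](C)(C)C(C)(C)C)cc(OC)cc2OC)c1C(=O)O
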